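**Retrosynthetic overview**
1. Numbering: ring A = C1–C5 + C10, ring B = C5–C10. C3 carries O-tigloyl, C4 Me, C5 Me, C7 isopropenyl, C8 C=O, C9 O-senecioyl, C10 H. β is the face of the C5 methyl, so the target is 3α,4β,5β,7α,9α,10α: a trans-decalin in which only the C5 methyl is axial.
2. The strategy rests on the methyl-bearing quaternary C5 at the ring A/ring B fusion, next to C10. Its C5–C6 bond is made by moving C6 from C10 to C5, which turns a spiro cyclopentane on ring A into ring B and leaves C9=C10.
3. Going backwards: both esters are attached last. The 9α-O comes from Rubottom oxidation of the 8(9)-silyl enol ether, which Li/NH3 reduction of a 9(10)-en-8-one delivers (this also sets 10α-H). The isopropenyl group comes from an acetone aldol at C7, and the enone from allylic oxidation of the 9(10)-octalin.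
4. The octalin comes from the tertiary spiro carbinol (MeLi on the spiro ketone). The 3α-O/4β-Me pair comes from hydroboration of a 3(4)-alkene anti to a C5 carbinol, itself made by asymmetric hydrogenation of the spiro enone.
5. Ring order: ring A is bought as 2-methylcyclohexenone. The cyclopentane is added by spiroannulation at the α′ carbon, before any β-oxygen exists. Ring B arises by expansion of the cyclopentane.

Key step: step 7

Assumption: the sense of induction in step 2 is taken from the behaviour of this catalyst type with tert-alkyl methyl ketones, the spiro carbon playing the tert-alkyl part; if it proves opposite, the (R)-ligand is used.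

Step 1
Reactants: 1 2-methylcyclohex-2-en-1-one; 2 1,4-dibromobutane
Product: 4 7-methylspiro[4.5]dec-7-en-6-one, via bromobutyl enone 3 (not isolated)
Conditions: LiN(iPr)2 (1.05 equiv), THF, −78 °C; 2 (1.3 equiv), DMPU, −78 → 0 °C; LiN(iPr)2 (1.1 equiv), −78 °C → rt
Reagents that add atoms: none
Why: Kinetic deprotonation of the enone can occur only at the α′ carbon (future C10), so SN2 alkylation followed by a 5-exo-tet intramolecular enolate alkylation closes the cyclopentane while no β-oxygen is yet present to be eliminated; no stereocentre is formed.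

Step 2
Reactants: 4 7-methylspiro[4.5]dec-7-en-6-one
Product: 5 (R)-7-methylspiro[4.5]dec-7-en-6-ol (5β-OH)
Conditions: RuCl2[(S)-tolbinap](pica) (0.5 mol %), KOtBu (5 mol %), H2 (10 atm), EtOH, 25 °C
Reagents that add atoms: none
Why: This is a carbonyl-selective asymmetric ketone hydrogenation with a diphosphine/2-(aminomethyl)pyridine ruthenium dichloride catalyst, a type suited to ketones flanked by a quaternary carbon; it leaves the alkene untouched, and hydride delivery to the α face sets the 5β carbinol, whose only task is to steer step 3.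

Step 3
Reactants: 5 (R)-7-methylspiro[4.5]dec-7-en-6-ol
Product: 7 (6S,7S,8R)-7-methylspiro[4.5]decane-6,8-diol (3α-OH, 4β-Me, 5β-OH), via boryl adduct 6 (not isolated)
Conditions: BH3·THF (3 equiv), THF, 0 °C → rt; then NaOH (3 M), H2O2 (30 %), 0 °C → rt
Reagents that add atoms: borane–tetrahydrofuran, B.C1CCOC1 (boron stays only in 6); hydrogen peroxide, OO
Why: Hydroboration–oxidation puts boron on the less substituted C3 and adds H and B syn from the α face, anti to the C5 oxygen, so the 3α-OH (formed with retention) is necessarily trans to the 4β-methyl.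

Step 4
Reactants: 7 (6S,7S,8R)-7-methylspiro[4.5]decane-6,8-diol
Product: 8 (6S,7R,8R)-7-methyl-8-(triisopropylsilyloxy)spiro[4.5]decan-6-ol
Conditions: iPr3SiOTf (1.05 equiv), 2,6-lutidine, CH2Cl2, −78 °C
Reagents that add atoms: triisopropylsilyl triflate, CC(C)[Si](OS(=O)(=O)C(F)(F)F)(C(C)C)C(C)C
Why: In this site-selective silylation the bulky silyl triflate takes the equatorial C3 hydroxyl, because the axial C5 hydroxyl is neopentyl and lies next to the spiro carbon.

Step 5
Reactants: 8 (6S,7R,8R)-7-methyl-8-(triisopropylsilyloxy)spiro[4.5]decan-6-ol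
Product: 9 (7S,8R)-7-methyl-8-(triisopropylsilyloxy)spiro[4.5]decan-6-one
Conditions: Dess–Martin periodinane, NaHCO3, CH2Cl2, 0 °C → rt
Reagents that add atoms: none
Why: Dess–Martin oxidation under buffered, non-basic conditions gives the β-silyloxy ketone without eliminating silanol and without touching C4, which already has the more stable equatorial methyl.

Step 6
Reactants: 9 (7S,8R)-7-methyl-8-(triisopropylsilyloxy)spiro[4.5]decan-6-one; 10 methyllithium
Product: 11 (6R,7S,8R)-6,7-dimethyl-8-(triisopropylsilyloxy)spiro[4.5]decan-6-ol (5α-OH epimer drawn; the 6S epimer is carried along)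
Conditions: CeCl3 (anhydrous, 1.5 equiv), 10 (1.5 equiv), THF, −78 °C; aq. NH4Cl
Reagents that add atoms: none
Why: 1,2-Addition of the weakly basic organocerium reagent to the hindered ketone outruns enolisation at C4 and the β-elimination that would follow, and the carbinol configuration does not matter because both epimers ionise to the same cation.

Step 7
Reactants: 11 (6R,7S,8R)-6,7-dimethyl-8-(triisopropylsilyloxy)spiro[4.5]decan-6-ol (with its 6S epimer)
Product: 14 3α-(triisopropylsilyloxy)-4β,5β-dimethyloctal-9(10)-ene, via spiro C5 cation 12 (not isolated), via decalyl C10 cation 13 (not isolated)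
Conditions: BF3·OEt2 (1.5 equiv), CH2Cl2, −78 → −30 °C, short contact; Et3N, then aq. NaHCO3
Reagents that add atoms: none
Why: BF3 ionises either carbinol epimer to the planar tertiary cation 12, the cyclopentane bond C10–C6 that stands axial on ring A and parallel to the empty orbital shifts suprafacially to C5 to give the tertiary cation 13, and loss of a C9 proton gives 14. The closest known reaction type is the Wagner–Meerwein ring expansion of cyclopentylcarbinyl cations, as in the acid-promoted conversion of spiro[4.5]decan-6-ols into octalins, driven by release of cyclopentane strain and of crowding at the spiro centre. Ring B is not closed by a cyclisation but grows from the five-membered ring through a 1,2-alkyl shift that inserts C5 (five to six members, new bond C5–C6). The new stereocentre C5 is controlled by the chair of ring A: an axial C4 methyl would clash 1,3-diaxially with the axial spiro methylene, so C3–O and C4–Me stay equatorial, the axial migrating CH2 lies on the α face, and its entry at C5 from α pushes the C5 methyl to β, cis to the C4 methyl. The alkyl shift must beat the C4→C5 hydride shift, which is disfavoured because it would place the charge next to the C3 oxygen, and low temperature with an early quench must forestall the onward C5→C10 methyl shift. Proton loss must occur at C9 and not at C1; the substrate offers only a modest bias here (the C1–H bonds sit in the ring that carries the C3–O dipole and the bulky silyl ether, whereas ring B is bare), so this is the chief risk of the route.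

Step 8
Reactants: 14 3α-(triisopropylsilyloxy)-4β,5β-dimethyloctal-9(10)-ene
Product: 15 3α-(triisopropylsilyloxy)-4β,5β-dimethyloctal-9(10)-en-8-one
Conditions: Rh2(cap)4 (cap = caprolactamate, 1 mol %), tBuOOH (5 equiv), K2CO3 (0.5 equiv), CH2Cl2, rt
Reagents that add atoms: tert-butyl hydroperoxide, CC(C)(C)OO
Why: Dirhodium-catalysed allylic oxidation attacks the ring methylene attached to the vinylic CH (C8) rather than C1 on the fully substituted alkene carbon, the same site preference as in the oxidation of 5-ene steroids to 7-ketones, and gives the conjugated enone.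

Step 9
Reactants: 15 3α-(triisopropylsilyloxy)-4β,5β-dimethyloctal-9(10)-en-8-one; 16 acetone
Product: 17 7α-(2-hydroxypropan-2-yl)-3α-(triisopropylsilyloxy)-4β,5β-dimethyloctal-9(10)-en-8-one
Conditions: LiN(iPr)2 (1.1 equiv), THF, −78 °C; ZnCl2 (1.1 equiv); 16 (3 equiv), −78 → −40 °C; aq. NH4Cl
Reagents that add atoms: none
Why: Kinetic α′-deprotonation at C7 is followed by aldol addition of the zinc enolate to acetone, which approaches from the α face away from the pseudoaxial C5 methyl and so sets the equatorial 7α side chain.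

Step 10
Reactants: 17 7α-(2-hydroxypropan-2-yl)-3α-(triisopropylsilyloxy)-4β,5β-dimethyloctal-9(10)-en-8-one
Product: 18 7α-isopropenyl-3α-(triisopropylsilyloxy)-4β,5β-dimethyloctal-9(10)-en-8-one (3α-silyloxyeremophila-9,11-dien-8-one)
Conditions: SOCl2 (1.5 equiv), pyridine, CH2Cl2, −30 → 0 °C
Reagents that add atoms: none
Why: E2-type dehydration of the tertiary chlorosulfite by pyridine at low temperature should remove one of the six unhindered methyl hydrogens rather than the shielded C7–H, which gives the isopropenyl group and leaves the C7 configuration untouched.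

Step 11
Reactants: 18 7α-isopropenyl-3α-(triisopropylsilyloxy)-4β,5β-dimethyloctal-9(10)-en-8-one
Product: 20 8-(trimethylsilyloxy)-3α-(triisopropylsilyloxy)-10αH-eremophila-8,11-diene, via lithium enolate 19 (not isolated)
Conditions: Li (2.5 equiv), NH3(l)/THF, tBuOH (1.0 equiv), −78 °C; isoprene; NH3 evaporated; Me3SiCl, Et3N, THF, −78 → 0 °C
Reagents that add atoms: lithium, [Li] (stays only in 19); chlorotrimethylsilane, C[Si](C)(C)Cl
Why: Dissolving-metal (Birch-type) reduction of the enone protonates C10 axially from the α face to give the trans-decalin and leaves the regiodefined 8(9)-enolate, which is silylated on oxygen, while the isolated isopropenyl group is not reduced.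

Step 12
Reactants: 20 8-(trimethylsilyloxy)-3α-(triisopropylsilyloxy)-10αH-eremophila-8,11-diene
Product: 22 9α-hydroxy-3α-(triisopropylsilyloxy)-10αH-eremophil-11-en-8-one, via silyloxy ketone 21 (not isolated)
Conditions: mCPBA (1.0 equiv), NaHCO3, CH2Cl2, −20 °C; then citric acid, MeOH, 0 °C
Reagents that add atoms: 3-chloroperbenzoic acid, O=C(OO)c1cccc(Cl)c1
Why: In the Rubottom oxidation the electron-rich silyl enol ether is epoxidised faster than the 1,1-disubstituted alkene and from the α face opposite the axial C5 methyl, so silyl migration and mild hydrolysis give the equatorial 9α-hydroxy ketone.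

Step 13
Reactants: 22 9α-hydroxy-3α-(triisopropylsilyloxy)-10αH-eremophil-11-en-8-one; 23 3-methylbut-2-enoic acid
Product: 24 9α-(3-methylbut-2-enoyloxy)-3α-(triisopropylsilyloxy)-10αH-eremophil-11-en-8-one
Conditions: 23 (1.5 equiv), DCC (1.5 equiv), DMAP (0.1 equiv), CH2Cl2, 0 °C → rt
Reagents that add atoms: none
Why: Steglich esterification acylates the only free hydroxyl under nearly neutral conditions, which avoids the vinylketene pathway of the acid chloride, epimerisation at C7 or C9, and drift of the alkene into conjugation.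

Step 14
Reactants: 24 9α-(3-methylbut-2-enoyloxy)-3α-(triisopropylsilyloxy)-10αH-eremophil-11-en-8-one
Product: 25 3α-hydroxy-9α-(3-methylbut-2-enoyloxy)-10αH-eremophil-11-en-8-one
Conditions: HF·pyridine, pyridine/THF, 0 °C → rt
Reagents that add atoms: none
Why: Fluoride-mediated desilylation in an acidic buffer cleaves the silyl ether without the basic conditions that would cause ester loss or isomerisation of the β,γ-unsaturated ketone.

Step 15
Reactants: 25 3α-hydroxy-9α-(3-methylbut-2-enoyloxy)-10αH-eremophil-11-en-8-one; 26 (E)-2-methylbut-2-enoic acid (tiglic acid)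
Product: 27 3α-[(E)-2-methylbut-2-enoyloxy]-9α-(3-methylbut-2-enoyloxy)-10αH-eremophil-11-en-8-one (CNP0375730.3)
Conditions: 26 (2 equiv), DCC (2 equiv), DMAP (0.2 equiv), CH2Cl2, rt
Reagents that add atoms: none
Why: Steglich esterification of the equatorial 3α-hydroxyl keeps the E geometry of the acid and completes the target without creating or disturbing a stereocentre.

**Compound list**
1 | 2-methylcyclohex-2-en-1-one | CC1=CCCCC1=O | starting material
2 | 1,4-dibromobutane | BrCCCCBr | starting material
3 | 6-(4-bromobutyl)-2-methylcyclohex-2-en-1-one (racemic) | CC1=CCCC(CCCCBr)C1=O | intermediate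
4 | 7-methylspiro[4.5]dec-7-en-6-one | CC1=CCCC2(CCCC2)C1=O | intermediate
5 | (R)-7-methylspiro[4.5]dec-7-en-6-ol | O[C@H]1C(C)=CCCC12CCCC2 | intermediate
6 | 3α-boryl-5β-boryloxy adduct of 5 | BO[C@H]1[C@@H](C)[C@H](B)CCC12CCCC2 | intermediate
7 | (6S,7S,8R)-7-methylspiro[4.5]decane-6,8-diol | O[C@H]1[C@@H](C)[C@H](O)CCC12CCCC2 | intermediate
8 | (6S,7R,8R)-7-methyl-8-(triisopropylsilyloxy)spiro[4.5]decan-6-ol | O[C@H]1[C@@H](C)[C@H](O[Si](C(C)C)(C(C)C)C(C)C)CCC12CCCC2 | intermediate
9 | (7S,8R)-7-methyl-8-(triisopropylsilyloxy)spiro[4.5]decan-6-one | O=C1[C@@H](C)[C@H](O[Si](C(C)C)(C(C)C)C(C)C)CCC12CCCC2 | intermediate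
10 | methyllithium | [Li]C | starting material
11 | (6R,7S,8R)-6,7-dimethyl-8-(triisopropylsilyloxy)spiro[4.5]decan-6-ol (6S epimer also used) | O[C@]1(C)[C@@H](C)[C@H](O[Si](C(C)C)(C(C)C)C(C)C)CCC12CCCC2 | intermediate
12 | spiro C5 cation | C[C+]1[C@@H](C)[C@H](O[Si](C(C)C)(C(C)C)C(C)C)CCC12CCCC2 | intermediate
13 | decalyl C10 cation | C1C[C@]2(C)[C@@H](C)[C@H](O[Si](C(C)C)(C(C)C)C(C)C)CC[C+]2CC1 | intermediate
14 | 3α-(triisopropylsilyloxy)-4β,5β-dimethyloctal-9(10)-ene | C1C[C@]2(C)[C@@H](C)[C@H](O[Si](C(C)C)(C(C)C)C(C)C)CCC2=CC1 | intermediate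
15 | 3α-(triisopropylsilyloxy)-4β,5β-dimethyloctal-9(10)-en-8-one | O=C1CC[C@]2(C)[C@@H](C)[C@H](O[Si](C(C)C)(C(C)C)C(C)C)CCC2=C1 | intermediate
16 | acetone | CC(C)=O | starting material
17 | 7α-(2-hydroxypropan-2-yl)-3α-(triisopropylsilyloxy)-4β,5β-dimethyloctal-9(10)-en-8-one | CC(C)(O)[C@@H]1C[C@]2(C)[C@@H](C)[C@H](O[Si](C(C)C)(C(C)C)C(C)C)CCC2=CC1=O | intermediate
18 | 7α-isopropenyl-3α-(triisopropylsilyloxy)-4β,5β-dimethyloctal-9(10)-en-8-one | C=C(C)[C@@H]1C[C@]2(C)[C@@H](C)[C@H](O[Si](C(C)C)(C(C)C)C(C)C)CCC2=CC1=O | intermediate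
19 | lithium 8(9)-enolate, 10αH | C=C(C)[C@@H]1C[C@]2(C)[C@@H](C)[C@H](O[Si](C(C)C)(C(C)C)C(C)C)CC[C@H]2C=C1[O-].[Li+] | intermediate
20 | 8-(trimethylsilyloxy)-3α-(triisopropylsilyloxy)-10αH-eremophila-8,11-diene | C=C(C)[C@@H]1C[C@]2(C)[C@@H](C)[C@H](O[Si](C(C)C)(C(C)C)C(C)C)CC[C@H]2C=C1O[Si](C)(C)C | intermediate
21 | 9α-(trimethylsilyloxy)-3α-(triisopropylsilyloxy)-10αH-eremophil-11-en-8-one | C=C(C)[C@@H]1C[C@]2(C)[C@@H](C)[C@H](O[Si](C(C)C)(C(C)C)C(C)C)CC[C@H]2[C@H](O[Si](C)(C)C)C1=O | intermediate
22 | 9α-hydroxy-3α-(triisopropylsilyloxy)-10αH-eremophil-11-en-8-one | C=C(C)[C@@H]1C[C@]2(C)[C@@H](C)[C@H](O[Si](C(C)C)(C(C)C)C(C)C)CC[C@H]2[C@H](O)C1=O | intermediate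
23 | 3-methylbut-2-enoic acid | CC(C)=CC(=O)O | starting material
24 | 9α-(3-methylbut-2-enoyloxy)-3α-(triisopropylsilyloxy)-10αH-eremophil-11-en-8-one | C=C(C)[C@@H]1C[C@]2(C)[C@@H](C)[C@H](O[Si](C(C)C)(C(C)C)C(C)C)CC[C@H]2[C@H](OC(=O)C=C(C)C)C1=O | intermediate
25 | 3α-hydroxy-9α-(3-methylbut-2-enoyloxy)-10αH-eremophil-11-en-8-one | C=C(C)[C@@H]1C[C@]2(C)[C@@H](C)[C@H](O)CC[C@H]2[C@H](OC(=O)C=C(C)C)C1=O | intermediate
26 | (E)-2-methylbut-2-enoic acid | C/C=C(\C)C(=O)O | starting material
27 | 3α-[(E)-2-methylbut-2-enoyloxy]-9α-(3-methylbut-2-enoyloxy)-10αH-eremophil-11-en-8-one (CNP0375730.3) | C=C(C)[C@@H]1C[C@]2(C)[C@@H](C)[C@H](OC(=O)/C(C)=C/C)CC[C@H]2[C@H](OC(=O)C=C(C)C)C1=O | target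

**Step count**
Total steps: 15. Longest linear sequence: 15 (from 1).

**Steps most likely to fail**

Step 7. Proton loss from the C10 cation may show little preference between C9 and C1. Longer acid contact may also let the C5 methyl move on to C10, or may strip the silyl ether after simple elimination.
- Fallback, from 11 back to 14: the ionisation is quenched early and regiocontrol is no longer asked of the cation. The alkene position is instead corrected afterwards by a radical process rather than a cationic one.
- The isomer 3α-(triisopropylsilyloxy)-4β,5β-dimethyloctal-1(10)-ene F1 is separated. This is easiest after step 8, which should pass it by because its reactive allylic methylene, C2, is flanked by the silyloxy carbon.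
- F1 is then equilibrated with 14 by hydrogen-atom-transfer alkene isomerisation ([N,N′-bis(3,5-di-tert-butylsalicylidene)cyclohexane-1,2-diaminato]cobalt chloride, PhSiH3, benzene, rt). This runs through the C10 radical and cannot move the methyl group, and repeated cycles feed 14.

Step 2. Facial discrimination may be poor because both flanks of the carbonyl are hindered.
- Fallback, from 4 back to 7: asymmetric catalysis is replaced by resolution at the unhindered C3 carbinol.
- Luche reduction (NaBH4, CeCl3·7H2O, MeOH) gives 5 together with (S)-7-methylspiro[4.5]dec-7-en-6-ol F2.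
- Hydroboration–oxidation as in step 3 gives 7 together with (6R,7R,8S)-7-methylspiro[4.5]decane-6,8-diol F3.
- Lipase-catalysed acylation (immobilised Candida antarctica lipase B, vinyl acetate, tBuOMe, 30 °C) should acylate the 8R carbinol faster, since it has a CH2 flank on one side and a CH(CH3) flank on the other. This gives (6S,7R,8R)-6-hydroxy-7-methylspiro[4.5]decan-8-yl acetate F4 and leaves F3 behind.
- Methanolysis of F4 (K2CO3, MeOH) returns 7.

Step 10. Elimination may run towards C7 and give the conjugated isopropylidene ketone, or the alkene may drift into conjugation afterwards.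
- Fallback, from 15 back to 18: the dehydration is replaced by a regiospecific reductive elimination.
- LiN(iPr)2 then Me3SiCl gives the cross-conjugated silyl dienol ether 8-(trimethylsilyloxy)-3α-(triisopropylsilyloxy)-4β,5β-dimethylocta-7,9(10)-diene F5.
- A Mukaiyama aldol addition to chloroacetone (TiCl4, CH2Cl2, −78 °C), again from the α face, gives the chlorohydrin 7α-(1-chloro-2-hydroxypropan-2-yl)-3α-(triisopropylsilyloxy)-4β,5β-dimethyloctal-9(10)-en-8-one F6.
- Zn with NaI in AcOH/EtOH removes Cl and OH and can place the alkene only between C11 and the former CH2Cl carbon, which gives 18.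

**Further compounds**
F1 | step 7 | 3α-(triisopropylsilyloxy)-4β,5β-dimethyloctal-1(10)-ene | C1C[C@]2(C)[C@@H](C)[C@H](O[Si](C(C)C)(C(C)C)C(C)C)CC=C2CC1
F2 | step 2 | (S)-7-methylspiro[4.5]dec-7-en-6-ol | O[C@@H]1C(C)=CCCC12CCCC2
F3 | step 2 | (6R,7R,8S)-7-methylspiro[4.5]decane-6,8-diol | O[C@@H]1[C@H](C)[C@@H](O)CCC12CCCC2
F4 | step 2 | (6S,7R,8R)-6-hydroxy-7-methylspiro[4.5]decan-8-yl acetate | O[C@H]1[C@@H](C)[C@H](OC(C)=O)CCC12CCCC2
F5 | step 10 | 8-(trimethylsilyloxy)-3α-(triisopropylsilyloxy)-4β,5β-dimethylocta-7,9(10)-diene | C[Si](C)(C)OC1=CC[C@]2(C)[C@@H](C)[C@H](O[Si](C(C)C)(C(C)C)C(C)C)CCC2=C1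
F6 | step 10 | 7α-(1-chloro-2-hydroxypropan-2-yl)-3α-(triisopropylsilyloxy)-4β,5β-dimethyloctal-9(10)-en-8-one (C11 epimers) | CC(O)(CCl)[C@@H]1C[C@]2(C)[C@@H](C)[C@H](O[Si](C(C)C)(C(C)C)C(C)C)CCC2=CC1=O
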